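**Retrosynthetic overview**
1. Target 19 ⇐ acetylation and esterification of the 3β,4α-diol 16 ⇐ C3 inversion (ketol 15) of the cis-diol 14 ⇐ α-face dihydroxylation of eudesma-3,7(11)-dien-8-one 13.
2. 13 ⇐ alkene conjugation of 12, the intramolecular Diels–Alder adduct of the acyclic tetraenone 11. Rings A and B close together in this one cycloaddition (bonds C1–C2 and C5–C10).
3. 11 ⇐ Wittig methylenation of keto-enal 10 ⇐ glycol cleavage of the C1–C6 ring bond of diol 8 ⇐ (S)-carvone 1 + methallyl bromide 2.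
4. Stereochemistry: C5 of carvone becomes C7, steers the cycloaddition (C5, C10) and is then erased. C4 and C3 follow from the trans-decalin. The side-chain centre is bought as acid 17.

Assumption: (R)-2-methylbutanoic acid 17 is taken as a purchasable single enantiomer; eudesmane numbering (C1–C15) is used for the acyclic and bicyclic compounds from 9 onward.

**Step 1**
Reactants: 1 (S)-(+)-carvone; 2 3-bromo-2-methylprop-1-ene
Product: 4 (5S,6R)-2-methyl-6-(2-methylprop-2-en-1-yl)-5-(prop-1-en-2-yl)cyclohex-2-en-1-one, via lithium dienolate of carvone 3 (not isolated)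
Conditions: LiN(i-Pr)2, THF, −78 °C; then 2, DMPU, −78 → −20 °C
Reagents that add atoms: none
Why: Kinetic α′-deprotonation gives the cross-conjugated dienolate, which is C-alkylated anti to the neighbouring isopropenyl group (enolate alkylation); the new C6 centre is only a relay and is erased in step 4.

**Step 2**
Reactants: 4 (5S,6R)-2-methyl-6-(2-methylprop-2-en-1-yl)-5-(prop-1-en-2-yl)cyclohex-2-en-1-one
Product: 7 (5R,6R)-6-hydroxy-2-methyl-6-(2-methylprop-2-en-1-yl)-5-(prop-1-en-2-yl)cyclohex-2-en-1-one, via lithium dienolate of the methallyl ketone 5 (not isolated), via lithium hydroperoxide salt 6 (not isolated)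
Conditions: LiN(i-Pr)2, THF, −78 °C; then O2, P(OEt)3, −78 → −40 °C; H2O
Reagents that add atoms: dioxygen O=O
Why: C6–H is the only kinetically accessible α-hydrogen, and the tetrasubstituted enolate is oxygenated by O2 with in-situ phosphite reduction of the hydroperoxide (enolate autoxidation); the C6 configuration (drawn anti to isopropenyl) is irrelevant.

**Step 3**
Reactants: 7 (5R,6R)-6-hydroxy-2-methyl-6-(2-methylprop-2-en-1-yl)-5-(prop-1-en-2-yl)cyclohex-2-en-1-one
Product: 8 (1R,5R,6R)-2-methyl-6-(2-methylprop-2-en-1-yl)-5-(prop-1-en-2-yl)cyclohex-2-ene-1,6-diol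
Conditions: NaBH4, CeCl3·7H2O, MeOH, −20 °C
Reagents that add atoms: none
Why: Luche 1,2-reduction of the enone gives the allylic 1,2-diol needed for cleavage; the C1 carbinol (major epimer drawn) is inconsequential because both epimers give the same product in step 4.

**Step 4**
Reactants: 8 (1R,5R,6R)-2-methyl-6-(2-methylprop-2-en-1-yl)-5-(prop-1-en-2-yl)cyclohex-2-ene-1,6-diol
Product: 10 (2E,5R)-2,8-dimethyl-6-oxo-5-(prop-1-en-2-yl)nona-2,8-dienal, via (2Z)-keto-enal 9 (not isolated)
Conditions: NaIO4 on silica gel, CH2Cl2, rt; filter; then I2 (2 mol %), visible light, rt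
Reagents that add atoms: none
Why: Periodate glycol cleavage (Malaprade reaction) opens the C1–C6 bond to the enal and the methallyl ketone without touching the stereocentre, and iodine-catalysed alkene isomerisation turns the ring-derived (Z)-2-methylenal into the much more stable (E)-enal that the cycloaddition needs.

**Step 5**
Reactants: 10 (2E,5R)-2,8-dimethyl-6-oxo-5-(prop-1-en-2-yl)nona-2,8-dienal
Product: 11 (5R,7E)-2,8-dimethyl-5-(prop-1-en-2-yl)deca-1,7,9-trien-4-one
Conditions: Ph3PCH3Br, KN(SiMe3)2, THF, 0 °C; then 10, −78 → −20 °C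
Reagents that add atoms: methyltriphenylphosphonium bromide C[P+](c1ccccc1)(c1ccccc1)c1ccccc1.[Br-]
Why: Wittig methylenation is much faster at the unhindered enal carbonyl than at the α-branched ketone at −78 °C and gives the (E)-1,3-diene.

**Step 6**
Reactants: 11 (5R,7E)-2,8-dimethyl-5-(prop-1-en-2-yl)deca-1,7,9-trien-4-one
Product: 12 (5R,7R,10R)-eudesma-3,11-dien-8-one
Conditions: PhMe (0.01 M), BHT (cat.), silylated sealed tube, 185 °C, 36 h; chromatography to remove the cis-fused and facial isomers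
Reagents that add atoms: none
Why: Thermal intramolecular Diels–Alder reaction of the (E)-diene with the tethered 1,1-disubstituted alkene closes rings A and B at once; a chair-like tether with the isopropenyl group equatorial and the anti (trans-fused) arrangement sets 5α-H and 10β-CH3 from the single carvone-derived centre.

**Step 7**
Reactants: 12 (5R,7R,10R)-eudesma-3,11-dien-8-one
Product: 13 (5R,10R)-eudesma-3,7(11)-dien-8-one
Conditions: DBU (0.2 equiv), PhMe, 60 °C
Reagents that add atoms: none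
Why: Base-catalysed alkene isomerisation through the C7 enolate (as isopulegone goes to pulegone) gives the conjugated tetrasubstituted isopropylidene enone and removes the relay stereocentre.

**Step 8**
Reactants: 13 (5R,10R)-eudesma-3,7(11)-dien-8-one
Product: 14 (3R,4S,5R,10R)-3,4-dihydroxyeudesm-7(11)-en-8-one
Conditions: OsO4 (2 mol %), NMO, acetone–H2O, rt
Reagents that add atoms: osmium tetroxide O=[Os](=O)(=O)=O; N-methylmorpholine N-oxide C[N+]1([O-])CCOCC1; water O
Why: Upjohn dihydroxylation attacks the electron-rich trisubstituted 3,4-alkene (not the electron-poor tetrasubstituted enone) from the α face opposite the axial angular methyl, setting 4α-OH/4β-CH3 and 3α-OH.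

**Step 9**
Reactants: 14 (3R,4S,5R,10R)-3,4-dihydroxyeudesm-7(11)-en-8-one
Product: 15 (4S,5R,10R)-4-hydroxyeudesm-7(11)-ene-3,8-dione
Conditions: 2-iodoxybenzoic acid (IBX), DMSO, rt
Reagents that add atoms: none
Why: IBX oxidation converts the secondary axial alcohol of the 1,2-diol into the ketone without glycol cleavage and leaves the tertiary alcohol.

**Step 10**
Reactants: 15 (4S,5R,10R)-4-hydroxyeudesm-7(11)-ene-3,8-dione
Product: 16 (3S,4S,5R,10R)-3,4-dihydroxyeudesm-7(11)-en-8-one
Conditions: NaBH4 (1 equiv), MeOH–CH2Cl2, −40 °C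
Reagents that add atoms: none
Why: Borohydride reduction with axial hydride delivery from the α face (the β side is blocked by the axial 4β-methyl) gives the equatorial 3β-alcohol, while the hindered cross-conjugated C8 enone is not reduced at −40 °C.

**Step 11**
Reactants: 16 (3S,4S,5R,10R)-3,4-dihydroxyeudesm-7(11)-en-8-one; 17 (R)-2-methylbutanoic acid
Product: 18 (3S,4S,5R,10R)-4-hydroxy-3-[(2R)-2-methylbutanoyloxy]eudesm-7(11)-en-8-one
Conditions: DCC, DMAP (10 mol %), CH2Cl2, 0 °C → rt
Reagents that add atoms: none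
Why: Steglich esterification acylates only the secondary 3β-hydroxyl (the tertiary one is inert here) and does not epimerise the α-centre of the aliphatic acid at this temperature.

**Step 12**
Reactants: 18 (3S,4S,5R,10R)-4-hydroxy-3-[(2R)-2-methylbutanoyloxy]eudesm-7(11)-en-8-one
Product: 19 (3S,4S,5R,10R)-4-acetoxy-3-[(2R)-2-methylbutanoyloxy]eudesm-7(11)-en-8-one
Conditions: Ac2O, DMAP, Et3N, CH2Cl2, 40 °C
Reagents that add atoms: acetic anhydride CC(=O)OC(C)=O
Why: DMAP-catalysed acetylation under forcing conditions esterifies the remaining tertiary equatorial alcohol without touching any stereocentre.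

**Compound list**
1 | (S)-(+)-carvone, (5S)-2-methyl-5-(prop-1-en-2-yl)cyclohex-2-en-1-one | CC1=CC[C@@H](CC1=O)C(C)=C | starting material
2 | 3-bromo-2-methylprop-1-ene (methallyl bromide) | CC(=C)CBr | starting material
3 | lithium (3S)-6-methyl-3-(prop-1-en-2-yl)cyclohexa-1,5-dien-1-olate (kinetic dienolate of 1) | CC1=CC[C@H](C(C)=C)C=C1[O-].[Li+] | intermediate
4 | (5S,6R)-2-methyl-6-(2-methylprop-2-en-1-yl)-5-(prop-1-en-2-yl)cyclohex-2-en-1-one | CC1=CC[C@H](C(C)=C)[C@@H](CC(C)=C)C1=O | intermediate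
5 | lithium (3R)-6-methyl-2-(2-methylprop-2-en-1-yl)-3-(prop-1-en-2-yl)cyclohexa-1,5-dien-1-olate (dienolate of 4) | CC1=CC[C@H](C(C)=C)C(CC(C)=C)=C1[O-].[Li+] | intermediate
6 | lithium salt of (5R,6R)-6-hydroperoxy-2-methyl-6-(2-methylprop-2-en-1-yl)-5-(prop-1-en-2-yl)cyclohex-2-en-1-one | CC1=CC[C@H](C(C)=C)[C@](O[O-])(CC(C)=C)C1=O.[Li+] | intermediate
7 | (5R,6R)-6-hydroxy-2-methyl-6-(2-methylprop-2-en-1-yl)-5-(prop-1-en-2-yl)cyclohex-2-en-1-one | CC1=CC[C@H](C(C)=C)[C@](O)(CC(C)=C)C1=O | intermediate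
8 | (1R,5R,6R)-2-methyl-6-(2-methylprop-2-en-1-yl)-5-(prop-1-en-2-yl)cyclohex-2-ene-1,6-diol (carvone numbering) | CC1=CC[C@H](C(C)=C)[C@](O)(CC(C)=C)[C@@H]1O | intermediate
9 | (2Z,5R)-2,8-dimethyl-6-oxo-5-(prop-1-en-2-yl)nona-2,8-dienal | O=C/C(C)=C\C[C@H](C(C)=C)C(=O)CC(C)=C | intermediate
10 | (2E,5R)-2,8-dimethyl-6-oxo-5-(prop-1-en-2-yl)nona-2,8-dienal | O=C/C(C)=C/C[C@H](C(C)=C)C(=O)CC(C)=C | intermediate
11 | (5R,7E)-2,8-dimethyl-5-(prop-1-en-2-yl)deca-1,7,9-trien-4-one | C=C/C(C)=C/C[C@H](C(C)=C)C(=O)CC(C)=C | intermediate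
12 | (5R,7R,10R)-eudesma-3,11-dien-8-one (trans-fused, 5α-H, 7β-isopropenyl, 10β-CH3) | C1=C(C)[C@@H]2C[C@H](C(C)=C)C(=O)C[C@@]2(C)CC1 | intermediate
13 | (5R,10R)-eudesma-3,7(11)-dien-8-one (trans-fused, 5α-H, 10β-CH3) | C1=C(C)[C@@H]2CC(=C(C)C)C(=O)C[C@@]2(C)CC1 | intermediate
14 | (3R,4S,5R,10R)-3,4-dihydroxyeudesm-7(11)-en-8-one (3α-OH, 4α-OH, 4β-CH3) | O[C@@H]1CC[C@]2(C)CC(=O)C(=C(C)C)C[C@H]2[C@]1(C)O | intermediate
15 | (4S,5R,10R)-4-hydroxyeudesm-7(11)-ene-3,8-dione (4α-OH) | O=C1CC[C@]2(C)CC(=O)C(=C(C)C)C[C@H]2[C@]1(C)O | intermediate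
16 | (3S,4S,5R,10R)-3,4-dihydroxyeudesm-7(11)-en-8-one (3β-OH, 4α-OH) | O[C@H]1CC[C@]2(C)CC(=O)C(=C(C)C)C[C@H]2[C@]1(C)O | intermediate
17 | (R)-2-methylbutanoic acid | CC[C@@H](C)C(O)=O | starting material
18 | (3S,4S,5R,10R)-4-hydroxy-3-[(2R)-2-methylbutanoyloxy]eudesm-7(11)-en-8-one | CC[C@@H](C)C(=O)O[C@H]1CC[C@]2(C)CC(=O)C(=C(C)C)C[C@H]2[C@]1(C)O | intermediate
19 | (3S,4S,5R,10R)-4-acetoxy-3-[(2R)-2-methylbutanoyloxy]eudesm-7(11)-en-8-one (CNP0111007.1) | CC[C@@H](C)C(=O)O[C@H]1CC[C@]2(C)CC(=O)C(=C(C)C)C[C@H]2[C@]1(C)OC(C)=O | target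

**Step count and risks**
Total step count: 12. Longest linear sequence: 12 steps (1 → 19).

The three steps most likely to fail:

Step 5 (methylenation of 10). The hydrogen at the stereocentre of 10 lies between the ketone and the isopropenyl group, so a basic ylide could epimerise it or conjugate the alkene, and that centre is the only source of asymmetry for step 6. The fallback sets out from 10 and avoids a phosphorus ylide. Me3SiCH2MgCl/CeCl3 (THF, −78 °C) adds only to the aldehyde and gives the β-hydroxysilane (5R,7E,9R)-9-hydroxy-2,8-dimethyl-5-(prop-1-en-2-yl)-10-(trimethylsilyl)deca-1,7-dien-4-one F1 (formed together with its 9S epimer). Acid-induced Peterson elimination (BF3·OEt2, CH2Cl2, −20 °C) then gives the diene, and the fallback comes back to the route at 11.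

Step 6 (intramolecular Diels–Alder). The dienophile is unactivated, so 185 °C is needed. The trans/cis ratio may be modest. Enolisation of the β,γ-unsaturated ketone before ring closure would lower the enantiomeric purity, because the facial isomers become enantiomers after step 7. The fallback sets out from 11 and masks the ketone by a redox detour. NaBH4 (MeOH, 0 °C) gives the carbinol (4S,5R,7E)-2,8-dimethyl-5-(prop-1-en-2-yl)deca-1,7,9-trien-4-ol F2 (with its 4R epimer), which has no enolisable centre. Heating (PhMe, 190 °C) gives the cycloadduct (5R,7R,8S,10R)-eudesma-3,11-dien-8-ol F3. Dess–Martin oxidation of the separated trans-fused adduct comes back to the route at 12.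

Step 12 (acetylation of the tertiary alcohol next to the bulky ester). The reaction may stall or eliminate. The fallback sets out from 15 and installs the acetate before the C3 hydroxyl exists, while C3 is still sp2. Ac2O, DMAP and Et3N (CH2Cl2, rt) acetylate the tertiary α-ketol to (4S,5R,10R)-4-acetoxyeudesm-7(11)-ene-3,8-dione F4. NaBH4 (MeOH, −78 °C, AcOH quench to suppress acetyl migration) gives (3S,4S,5R,10R)-4-acetoxy-3-hydroxyeudesm-7(11)-en-8-one F5. Steglich esterification with 17 (DCC, DMAP, CH2Cl2, 0 °C) comes back to the route at 19.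

**Further compounds**
F1 | step 5 | (5R,7E,9R)-9-hydroxy-2,8-dimethyl-5-(prop-1-en-2-yl)-10-(trimethylsilyl)deca-1,7-dien-4-one | C[Si](C)(C)C[C@H](O)/C(C)=C/C[C@H](C(C)=C)C(=O)CC(C)=C
F2 | step 6 | (4S,5R,7E)-2,8-dimethyl-5-(prop-1-en-2-yl)deca-1,7,9-trien-4-ol | C=C/C(C)=C/C[C@H](C(C)=C)[C@@H](O)CC(C)=C
F3 | step 6 | (5R,7R,8S,10R)-eudesma-3,11-dien-8-ol | C1=C(C)[C@@H]2C[C@H](C(C)=C)[C@@H](O)C[C@@]2(C)CC1
F4 | step 12 | (4S,5R,10R)-4-acetoxyeudesm-7(11)-ene-3,8-dione | O=C1CC[C@]2(C)CC(=O)C(=C(C)C)C[C@H]2[C@]1(C)OC(C)=O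
F5 | step 12 | (3S,4S,5R,10R)-4-acetoxy-3-hydroxyeudesm-7(11)-en-8-one | O[C@H]1CC[C@]2(C)CC(=O)C(=C(C)C)C[C@H]2[C@]1(C)OC(C)=O
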